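**Str​ategy.** The route rests on cutting the C4=C5 olefin of the ten-membered ring. Because O15 and O6 lie cis across that bond, one silicon atom can bridge them. Ring-closing metathesis inside a thirteen-membered diisopropylsilylene diether then joins the C5 vinyl and C4 methylidene carbons. This single operation closes the carbocycle transannularly and the seven-membered dioxasilepine, and the small ring fixes the olefin geometry. The precursor already carries all five stereocentres, the C8 ester, the C12 methyl ester and the Z C1=C10 olefin.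

Key step: step 22

Assumption: atoms are numbered as in germacranes (ring C1–C10, C14 on C10, C15 on C4, C11–C13 in the lactone arm), and the free 4-hydroxy ester of the side chain is taken to tolerate acetic-acid-buffered fluoride, so its silyl ether is cleaved last.

**Part A – C6–C8/C11–C13 aldehyde**

Step 1
Reactants: 1 (S)-2-methylbutanedioic acid
Product: 2 (S)-3-methyloxolane-2,5-dione
Conditions: AcCl, reflux
Reagents that add atoms: none
Why: Cyclodehydration of a 1,4-diacid by acetyl chloride (mixed-anhydride exchange) should give the five-membered anhydride without touching the future C11 stereocentre.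

Step 2
Reactants: 2 (S)-3-methyloxolane-2,5-dione; 3 (S)-4-benzyl-1,3-oxazolidin-2-one
Product: 5 (2S)-4-[(4S)-4-benzyl-2-oxo-1,3-oxazolidin-3-yl]-2-methyl-4-oxobutanoic acid, via N-lithio oxazolidinone 4 (not isolated)
Conditions: n-BuLi, THF, −78 °C; 2, −78 to 0 °C; 1 M HCl
Reagents that add atoms: none
Why: Ring-opening N-acylation of the lithiated oxazolidinone by a cyclic anhydride should occur at the carbonyl flanked by CH2 and not at the one shielded by the methyl branch, so the free acid ends up next to the stereocentre (any minor regioisomer is removed here).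

Step 3
Reactants: 5 (2S)-4-[(4S)-4-benzyl-2-oxo-1,3-oxazolidin-3-yl]-2-methyl-4-oxobutanoic acid
Product: 6 methyl (2S)-4-[(4S)-4-benzyl-2-oxo-1,3-oxazolidin-3-yl]-2-methyl-4-oxobutanoate
Conditions: Me3SiCHN2, MeOH/toluene, 0 °C
Reagents that add atoms: trimethylsilyldiazomethane, C[Si](C)(C)C=[N+]=[N-]
Why: O-Methylation of a carboxylic acid with a diazoalkane is neutral and should leave the imide and the α-stereocentre intact.

Step 4
Reactants: 6 methyl (2S)-4-[(4S)-4-benzyl-2-oxo-1,3-oxazolidin-3-yl]-2-methyl-4-oxobutanoate; 7 prop-2-enal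
Product: 9 methyl (2S,3S,4R)-3-{[(4S)-4-benzyl-2-oxo-1,3-oxazolidin-3-yl]carbonyl}-4-hydroxy-2-methylhex-5-enoate, via dibutylboron Z-enolate 8 (not isolated)
Conditions: n-Bu2BOTf, i-Pr2NEt, CH2Cl2, 0 °C; 7, −78 to 0 °C; pH 7 buffer, MeOH, H2O2
Reagents that add atoms: none
Why: Evans syn-aldol reaction, in which the boron Z-enolate forms at the imide α-CH2 (not at the ester α-CH) and adds to the enal through a Zimmerman–Traxler chair on the face away from the benzyl group, so that C7 and C6 are set syn under auxiliary control.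

Step 5
Reactants: 9 syn-aldol adduct
Product: 10 methyl (2S,3S,4R)-3-{[(4S)-4-benzyl-2-oxo-1,3-oxazolidin-3-yl]carbonyl}-2-methyl-4-[(triethylsilyl)oxy]hex-5-enoate
Conditions: Et3SiOTf, 2,6-lutidine, CH2Cl2, −78 °C
Reagents that add atoms: triethylsilyl trifluoromethanesulfonate, CC[Si](CC)(CC)OS(=O)(=O)C(F)(F)F
Why: Silylation of a secondary alcohol with a silyl triflate and a hindered pyridine is fast at low temperature and blocks the C6 hydroxyl before it can lactonise onto the C12 ester.

Step 6
Reactants: 10 triethylsilyl ether of the aldol adduct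
Product: 11 methyl (2S,3S,4R)-3-[(ethylsulfanyl)carbonyl]-2-methyl-4-[(triethylsilyl)oxy]hex-5-enoate
Conditions: EtSH, n-BuLi, THF, 0 °C; aq. NH4Cl
Reagents that add atoms: ethanethiol, CCS
Why: Thiolate transacylation displaces the oxazolidinone at the activated exocyclic imide carbonyl and should spare the methyl ester and the silyl ether.

Step 7
Reactants: 11 thioester
Product: 12 methyl (2S,3S,4R)-3-formyl-2-methyl-4-[(triethylsilyl)oxy]hex-5-enoate
Conditions: Et3SiH, Pd/CaCO3 poisoned with Pb(OAc)2, acetone, rt
Reagents that add atoms: none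
Why: Fukuyama reduction stops at the aldehyde and is selective for the thioester over the methyl ester, and the poisoned palladium catalyst should spare the terminal olefin.

**Part B – C9–C10/C1–C4/C15 allylic chloride**

Step 8
Reactants: 13 2-methylidenepropane-1,3-diol
Product: 14 2-{[(tert-butyldimethylsilyl)oxy]methyl}prop-2-en-1-ol
Conditions: NaH (1 equiv), THF, 0 °C; t-BuMe2SiCl, rt
Reagents that add atoms: tert-butyldimethylsilyl chloride, CC(C)(C)[Si](C)(C)Cl
Why: Monosilylation of a symmetrical diol through its sparingly soluble monosodium alkoxide should stop after one silyl group.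

Step 9
Reactants: 14 mono-silyl ether
Product: 16 ethyl 4-{[(tert-butyldimethylsilyl)oxy]methyl}pent-4-enoate, via mixed ketene acetal 15 (not isolated)
Conditions: MeC(OEt)3, EtCO2H (cat.), 140 °C
Reagents that add atoms: triethyl orthoacetate, CCOC(C)(OCC)OCC
Why: Johnson–Claisen rearrangement, a [3,3] shift of the ketene acetal that transposes the olefin to the C4 methylidene and adds C2 and C1 without involving any stereocentre.

Step 10
Reactants: 16 ethyl ester
Product: 17 4-{[(tert-butyldimethylsilyl)oxy]methyl}pent-4-enal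
Conditions: i-Bu2AlH (1.1 equiv), CH2Cl2, −78 °C
Reagents that add atoms: none
Why: Partial ester reduction by a dialkylaluminium hydride proceeds through a tetrahedral aluminate that is stable at −78 °C and releases the aldehyde only on work-up.

Step 11
Reactants: 17 aldehyde
Product: 18 ethyl (2Z)-6-{[(tert-butyldimethylsilyl)oxy]methyl}-2-methylhepta-2,6-dienoate
Conditions: (CF3CH2O)2P(O)CH(CH3)CO2Et, KN(SiMe3)2, 18-crown-6, THF, −78 °C
Reagents that add atoms: ethyl 2-[bis(2,2,2-trifluoroethoxy)phosphoryl]propanoate, CCOC(=O)C(C)P(=O)(OCC(F)(F)F)OCC(F)(F)F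
Why: Still–Gennari olefination, in which the electron-poor phosphonate with a dissociated potassium ion eliminates from the kinetic adduct and should give the Z trisubstituted enoate, placing C9 cis to C2 as the target requires.

Step 12
Reactants: 18 Z-enoate
Product: 19 (2Z)-6-{[(tert-butyldimethylsilyl)oxy]methyl}-2-methylhepta-2,6-dien-1-ol
Conditions: i-Bu2AlH (2.2 equiv), CH2Cl2, −78 °C
Reagents that add atoms: none
Why: 1,2-Reduction of an α,β-unsaturated ester with a dialkylaluminium hydride gives the allylic alcohol without change of olefin geometry.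

Step 13
Reactants: 19 Z-allylic alcohol
Product: 21 tert-butyl{[(5Z)-7-chloro-6-methyl-2-methylidenehept-5-en-1-yl]oxy}dimethylsilane, via allylic mesylate 20 (not isolated)
Conditions: MsCl, 2,4,6-collidine, LiCl, DMF, 0 °C
Reagents that add atoms: lithium chloride, [Li+].[Cl-]
Why: Chloride displaces the mesylate formed in situ by direct SN2 substitution at the primary carbon, which should keep the Z geometry and avoid allylic transposition.

**Part C – side-chain acid**

Step 14
Reactants: 22 methyl (R)-3-hydroxy-2-methylpropanoate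
Product: 23 methyl (R)-3-[(tert-butyldiphenylsilyl)oxy]-2-methylpropanoate
Conditions: t-BuPh2SiCl, imidazole, CH2Cl2, rt
Reagents that add atoms: tert-butyldiphenylsilyl chloride, CC(C)(C)[Si](Cl)(c1ccccc1)c1ccccc1
Why: Standard silylation of a primary alcohol under imidazole buffering, which does not epimerise the ester α-carbon.

Step 15
Reactants: 23 silyl-protected ester
Product: 24 (S)-3-[(tert-butyldiphenylsilyl)oxy]-2-methylpropan-1-ol
Conditions: i-Bu2AlH (2.2 equiv), CH2Cl2, −78 to 0 °C
Reagents that add atoms: none
Why: Hydride reduction of the ester to the primary alcohol leaves a stereocentre that can no longer epimerise.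

Step 16
Reactants: 24 primary alcohol
Product: 25 (R)-tert-butyl(3-iodo-2-methylpropoxy)diphenylsilane
Conditions: I2, PPh3, imidazole, CH2Cl2, 0 °C to rt
Reagents that add atoms: iodine, II
Why: Appel-type iodination by SN2 displacement of an oxyphosphonium ion at a non-stereogenic primary carbon.

Step 17
Reactants: 25 primary iodide
Product: 27 (S)-4-[(tert-butyldiphenylsilyl)oxy]-3-methylbutanoic acid, via primary alkyllithium 26 (not isolated)
Conditions: t-BuLi (2 equiv), Et2O, −78 °C; CO2; 1 M HCl
Reagents that add atoms: carbon dioxide, O=C=O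
Why: Lithium–iodine exchange followed by carboxylation of the alkyllithium is a one-carbon homologation that leaves the β-stereocentre (C3′) untouched.

**Part D – union, macrocycle, key step, endgame**

Step 18
Reactants: 21 Z-allylic chloride; 12 C8 aldehyde
Product: 29 methyl (2S,3R,4S,6Z)-11-[(tert-butyldimethylsilyl)oxy]-4-hydroxy-2,6-dimethyl-10-methylidene-3-{(1R)-1-[(triethylsilyl)oxy]prop-2-en-1-yl}undec-6-enoate, via allylbarium chloride 28 (not isolated)
Conditions: BaI2, lithium biphenylide (LiC12H10, 2 equiv), THF, rt; 21, −78 °C; 12, −78 °C; aq. NH4Cl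
Reagents that add atoms: none
Why: Barbier-type carbonyl allylation with an allylic barium reagent, a class that attacks aldehydes through the unsubstituted α-carbon with retention of olefin geometry at −78 °C, so C8–C9 should form with the Z C1=C10 olefin intact, and the C8 carbinol is expected to arise by Felkin–Anh attack anti to the bulky silyloxy-bearing C6 branch (8S, syn to the C7 substituent).

Step 19
Reactants: 29 C8 alcohol; 27 side-chain acid
Product: 30 C8 ester (29 acylated on the C8 oxygen by the (S)-4-silyloxy-3-methylbutanoyl group; O6 triethylsilyl and O15 tert-butyldimethylsilyl retained)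
Conditions: EDC·HCl, DMAP, CH2Cl2, 0 °C to rt
Reagents that add atoms: none
Why: Steglich esterification acylates the only free hydroxyl, and the stereocentres are not involved.

Step 20
Reactants: 30 C8 ester
Product: 31 C6,C15-diol (seco compound with free O6–H and O15–H, C8 ester, C12 methyl ester, side-chain silyl ether)
Conditions: HF·pyridine, pyridine, THF, 0 °C to rt
Reagents that add atoms: none
Why: Pyridine-buffered fluoride cleaves the secondary triethylsilyl and primary tert-butyldimethylsilyl ethers much faster than the tert-butyldiphenylsilyl ether, so only O6 and O15 should be exposed.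

Step 21
Reactants: 31 C6,C15-diol
Product: 33 thirteen-membered diisopropylsilylene diether (O6–Si–O15 bridge; C5 vinyl, C4 methylidene, Z C1=C10), via O15 silyl triflate 32 (not isolated)
Conditions: i-Pr2Si(OTf)2, 2,6-lutidine, CH2Cl2 (1 mM, slow addition), −20 °C to rt
Reagents that add atoms: diisopropylsilyl bis(trifluoromethanesulfonate), CC(C)[Si](OS(=O)(=O)C(F)(F)F)(OS(=O)(=O)C(F)(F)F)C(C)C
Why: Silylene diether formation from a diol and a silyl bis(triflate), in which the primary allylic O15 hydroxyl reacts first and the alkoxysilyl triflate is then trapped by the C6 hydroxyl, with high dilution favouring the thirteen-membered closure over chain growth.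

Step 22
Reactants: 33 thirteen-membered silylene diether
Product: 34 silylene-bridged cyclodeca-1(10),4-diene (seven-membered dioxasilepine fused across C4=C5–C6 of the ten-membered carbocycle)
Conditions: second-generation Grubbs catalyst RuCl2(=CHPh)(PCy3)(H2IMes) (10 mol %), toluene (1 mM), 80 °C, argon sparge
Reagents that add atoms: none
Why: Olefin metathesis by the Chauvin mechanism: the ruthenium benzylidene exchanges onto the monosubstituted C5 vinyl group, the new alkylidene undergoes [2+2] cycloaddition with the 1,1-disubstituted C4 methylidene, and cycloreversion expels ethene to form C4=C5. The closest known reaction type is temporary silicon-tethered ring-closing metathesis of allyl/methallyl bis-alkoxysilanes to trisubstituted dioxasilepines, run here across a pre-formed macrocycle (transannular ring-closing metathesis). The seven-membered dioxasilepine closes by ordinary ring-closing metathesis of the two tethered olefins, and the ten-membered carbocycle closes in the same event by transannular contraction of the thirteen-membered ring, so no end-to-end medium-ring cyclisation is needed. No stereocentre is formed or touched. The selectivity needed is the geometry of C4=C5, and the seven-membered ring secures it because it can hold only the arrangement with C15 and C6 cis, which is the trans-in-ring olefin of the carbocycle. Attack of the C5 alkylidene on the ring olefin C1=C10 would need a ruthenacyclobutane substituted at all three carbons and should be slower than attack on the methylidene held close by the short O–Si–O link.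

Step 23
Reactants: 34 silylene-bridged cyclodecadiene
Product: 36 6,12-lactone with silyl-protected side chain (target bearing tert-butyldiphenylsilyl on the side-chain oxygen), via C6,C15-diol methyl ester 35 (not isolated)
Conditions: HF·pyridine, pyridine, THF, 0 °C; then PPTS, CH2Cl2, rt
Reagents that add atoms: none
Why: Fluoride cleaves the cyclic dialkoxysilane while the tert-butyldiphenylsilyl ether survives, and the freed C6 hydroxyl then closes the γ-lactone onto the C12 methyl ester by acid-catalysed transesterification, the five-membered ring being favoured over any closure from O15.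

Step 24
Reactants: 36 silyl-protected lactone
Product: 37 CNP0160815.1 (target)
Conditions: Bu4NF, AcOH (1:1), THF, 0 °C to rt
Reagents that add atoms: none
Why: Fluoride-mediated cleavage of the primary tert-butyldiphenylsilyl ether, buffered with acetic acid so that no free alkoxide can attack the side-chain ester or epimerise C11.

**Compound list**

1 | (S)-2-methylbutanedioic acid | OC(=O)C[C@H](C)C(=O)O | starting material
2 | (S)-3-methyloxolane-2,5-dione | C[C@H]1CC(=O)OC1=O | intermediate
3 | (S)-4-benzyl-1,3-oxazolidin-2-one | O=C1N[C@@H](Cc2ccccc2)CO1 | starting material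
4 | N-lithio derivative of 3 | [Li]N1[C@@H](Cc2ccccc2)COC1=O | intermediate
5 | (2S)-4-[(4S)-4-benzyl-2-oxo-1,3-oxazolidin-3-yl]-2-methyl-4-oxobutanoic acid | OC(=O)[C@@H](C)CC(=O)N1[C@@H](Cc2ccccc2)COC1=O | intermediate
6 | methyl (2S)-4-[(4S)-4-benzyl-2-oxo-1,3-oxazolidin-3-yl]-2-methyl-4-oxobutanoate | COC(=O)[C@@H](C)CC(=O)N1[C@@H](Cc2ccccc2)COC1=O | intermediate
7 | prop-2-enal | C=CC=O | starting material
8 | dibutylboron Z-enolate of 6 | COC(=O)[C@@H](C)/C=C(\OB(CCCC)CCCC)N1[C@@H](Cc2ccccc2)COC1=O | intermediate
9 | methyl (2S,3S,4R)-3-{[(4S)-4-benzyl-2-oxo-1,3-oxazolidin-3-yl]carbonyl}-4-hydroxy-2-methylhex-5-enoate | C=C[C@@H](O)[C@H]([C@H](C)C(=O)OC)C(=O)N1[C@@H](Cc2ccccc2)COC1=O | intermediate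
10 | 4-O-triethylsilyl ether of 9 | C=C[C@@H](O[Si](CC)(CC)CC)[C@H]([C@H](C)C(=O)OC)C(=O)N1[C@@H](Cc2ccccc2)COC1=O | intermediate
11 | methyl (2S,3S,4R)-3-[(ethylsulfanyl)carbonyl]-2-methyl-4-[(triethylsilyl)oxy]hex-5-enoate | C=C[C@@H](O[Si](CC)(CC)CC)[C@H]([C@H](C)C(=O)OC)C(=O)SCC | intermediate
12 | methyl (2S,3S,4R)-3-formyl-2-methyl-4-[(triethylsilyl)oxy]hex-5-enoate | C=C[C@@H](O[Si](CC)(CC)CC)[C@H]([C@H](C)C(=O)OC)C=O | intermediate
13 | 2-methylidenepropane-1,3-diol | C=C(CO)CO | starting material
14 | 2-{[(tert-butyldimethylsilyl)oxy]methyl}prop-2-en-1-ol | C=C(CO)CO[Si](C)(C)C(C)(C)C | intermediate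
15 | 1-ethoxyethenyl ether of 14 (mixed ketene acetal) | C=C(OCC)OCC(=C)CO[Si](C)(C)C(C)(C)C | intermediate
16 | ethyl 4-{[(tert-butyldimethylsilyl)oxy]methyl}pent-4-enoate | CCOC(=O)CCC(=C)CO[Si](C)(C)C(C)(C)C | intermediate
17 | 4-{[(tert-butyldimethylsilyl)oxy]methyl}pent-4-enal | O=CCCC(=C)CO[Si](C)(C)C(C)(C)C | intermediate
18 | ethyl (2Z)-6-{[(tert-butyldimethylsilyl)oxy]methyl}-2-methylhepta-2,6-dienoate | CCOC(=O)/C(C)=C\CCC(=C)CO[Si](C)(C)C(C)(C)C | intermediate
19 | (2Z)-6-{[(tert-butyldimethylsilyl)oxy]methyl}-2-methylhepta-2,6-dien-1-ol | OC/C(C)=C\CCC(=C)CO[Si](C)(C)C(C)(C)C | intermediate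
20 | methanesulfonate of 19 | CS(=O)(=O)OC/C(C)=C\CCC(=C)CO[Si](C)(C)C(C)(C)C | intermediate
21 | tert-butyl{[(5Z)-7-chloro-6-methyl-2-methylidenehept-5-en-1-yl]oxy}dimethylsilane | ClC/C(C)=C\CCC(=C)CO[Si](C)(C)C(C)(C)C | intermediate
22 | methyl (R)-3-hydroxy-2-methylpropanoate | COC(=O)[C@H](C)CO | starting material
23 | methyl (R)-3-[(tert-butyldiphenylsilyl)oxy]-2-methylpropanoate | COC(=O)[C@H](C)CO[Si](c1ccccc1)(c1ccccc1)C(C)(C)C | intermediate
24 | (S)-3-[(tert-butyldiphenylsilyl)oxy]-2-methylpropan-1-ol | OC[C@H](C)CO[Si](c1ccccc1)(c1ccccc1)C(C)(C)C | intermediate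
25 | (R)-tert-butyl(3-iodo-2-methylpropoxy)diphenylsilane | IC[C@H](C)CO[Si](c1ccccc1)(c1ccccc1)C(C)(C)C | intermediate
26 | alkyllithium from 25 (stereocentre unchanged) | [Li]C[C@H](C)CO[Si](c1ccccc1)(c1ccccc1)C(C)(C)C | intermediate
27 | (S)-4-[(tert-butyldiphenylsilyl)oxy]-3-methylbutanoic acid | OC(=O)C[C@H](C)CO[Si](c1ccccc1)(c1ccccc1)C(C)(C)C | intermediate
28 | Z-allylbarium chloride from 21 | Cl[Ba]C/C(C)=C\CCC(=C)CO[Si](C)(C)C(C)(C)C | intermediate
29 | methyl (2S,3R,4S,6Z)-11-[(tert-butyldimethylsilyl)oxy]-4-hydroxy-2,6-dimethyl-10-methylidene-3-{(1R)-1-[(triethylsilyl)oxy]prop-2-en-1-yl}undec-6-enoate (C8 alcohol) | C=C[C@@H](O[Si](CC)(CC)CC)[C@H]([C@H](C)C(=O)OC)[C@@H](O)C/C(C)=C\CCC(=C)CO[Si](C)(C)C(C)(C)C | intermediate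
30 | C8 ester: 29 acylated on O8 by (S)-4-[(tert-butyldiphenylsilyl)oxy]-3-methylbutanoyl; configurations unchanged | C=C[C@@H](O[Si](CC)(CC)CC)[C@H]([C@H](C)C(=O)OC)[C@@H](OC(=O)C[C@H](C)CO[Si](c1ccccc1)(c1ccccc1)C(C)(C)C)C/C(C)=C\CCC(=C)CO[Si](C)(C)C(C)(C)C | intermediate
31 | C6,C15-diol: 30 without the triethylsilyl and tert-butyldimethylsilyl groups | C=C[C@@H](O)[C@H]([C@H](C)C(=O)OC)[C@@H](OC(=O)C[C@H](C)CO[Si](c1ccccc1)(c1ccccc1)C(C)(C)C)C/C(C)=C\CCC(=C)CO | intermediate
32 | O15 diisopropyl(trifluoromethanesulfonyloxy)silyl ether of 31 | C=C[C@@H](O)[C@H]([C@H](C)C(=O)OC)[C@@H](OC(=O)C[C@H](C)CO[Si](c1ccccc1)(c1ccccc1)C(C)(C)C)C/C(C)=C\CCC(=C)CO[Si](C(C)C)(C(C)C)OS(=O)(=O)C(F)(F)F | intermediate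
33 | thirteen-membered diisopropylsilylene diether (ring C6, O, Si, O, C15, C4, C3, C2, C1, C10, C9, C8, C7; C5 vinyl on C6, methylidene on C4, Z C1=C10, C8 ester, C12 methyl ester) | C=C[C@H]1O[Si](C(C)C)(C(C)C)OCC(=C)CC/C=C(/C)C[C@H](OC(=O)C[C@H](C)CO[Si](c2ccccc2)(c2ccccc2)C(C)(C)C)[C@H]1[C@H](C)C(=O)OC | intermediate
34 | silylene-bridged cyclodecadiene (ten-membered carbocycle with Z C1=C10 and trans-in-ring C4=C5; seven-membered O6–Si–O15 dioxasilepine) | C/C1=C/CC/C2=C/[C@@H](O[Si](C(C)C)(C(C)C)OC2)[C@H]([C@H](C)C(=O)OC)[C@@H](OC(=O)C[C@H](C)CO[Si](c3ccccc3)(c3ccccc3)C(C)(C)C)C1 | intermediate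
35 | C6,C15-diol methyl ester of the cyclodecadiene | C/C1=C/CC/C(CO)=C/[C@@H](O)[C@H]([C@H](C)C(=O)OC)[C@@H](OC(=O)C[C@H](C)CO[Si](c2ccccc2)(c2ccccc2)C(C)(C)C)C1 | intermediate
36 | 6,12-lactone with tert-butyldiphenylsilyl-protected side chain | C/C1=C/CC/C(CO)=C/[C@H]2OC(=O)[C@@H](C)[C@@H]2[C@@H](OC(=O)C[C@H](C)CO[Si](c3ccccc3)(c3ccccc3)C(C)(C)C)C1 | intermediate
37 | CNP0160815.1 (6R,7R,8S,11S,3′S; 1(10)Z; C15 cis to C6 across C4=C5) | C/C1=C/CC/C(CO)=C/[C@H]2OC(=O)[C@@H](C)[C@@H]2[C@@H](OC(=O)C[C@H](C)CO)C1 | target

**Totals.** 24 steps in all. The longest linear sequence is 14 steps (steps 1–7 and 18–24, from 1).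

**Steps most likely to fail**

1. Step 22. The bicyclic product is strained, so closure may be slower than intermolecular metathesis (oligomer formation) or than ring-opening attack of the C5 alkylidene on the C1=C10 olefin. The fallback sets out from diol 31 and replaces the one-silicon bridge by a longer, more flexible two-silicon bridge. 1,3-Dichloro-1,1,3,3-tetraisopropyldisiloxane with imidazole under high dilution should give the fifteen-membered tetraisopropyldisiloxane-1,3-diyl diether F1. Metathesis with the same ruthenium catalyst then has to close a nine-membered disiloxane ring together with the carbocycle, giving the disiloxane-bridged cyclodecadiene F2, in which the bicycle is less strained but the cis arrangement of C15 and C6 is still favoured. Buffered HF·pyridine removes the disiloxane, and the route is rejoined at 35 and then 36.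

2. Step 18. The aldehyde is α-branched with two bulky arms, so facial discrimination in the allylation may be poor and give both C8 epimers. The fallback sets out from 29 as the epimer mixture and moves control of C8 from the substrate to a reagent. Buffered Dess–Martin oxidation should give the β,γ-unsaturated C8 ketone F3 without conjugation of the olefin. Corey–Bakshi–Shibata reduction with (R)-2-methyl-CBS-oxazaborolidine and catecholborane at −78 °C should then deliver hydride to the face that gives the 8S carbinol, the branched C7 side acting as the large group, and the route is rejoined at 29.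

3. Step 21. Silylation between molecules may outrun ring closure at the hindered C6 hydroxyl and give linear or cyclic oligomers. The fallback sets out from diol 31 and separates the two Si–O bond formations. Chlorodiisopropylsilane with imidazole at −40 °C should silylate only the primary O15 hydroxyl and give the hydridosilyl ether F4, which can be purified. Ring closure then occurs by dehydrogenative Si–O coupling with the C6 hydroxyl, catalysed by Rh2(O2CC3F7)4 under dilution, a step that is unimolecular from the start, and the route is rejoined at 33.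

**Further compounds**

F1 | step 22 | fifteen-membered 1,1,3,3-tetraisopropyldisiloxane-1,3-diyl diether of 31 (O6–Si–O–Si–O15 bridge) | C=C[C@H]1O[Si](C(C)C)(C(C)C)O[Si](C(C)C)(C(C)C)OCC(=C)CC/C=C(/C)C[C@H](OC(=O)C[C@H](C)CO[Si](c2ccccc2)(c2ccccc2)C(C)(C)C)[C@H]1[C@H](C)C(=O)OC
F2 | step 22 | disiloxane-bridged cyclodecadiene (nine-membered O6–Si–O–Si–O15 ring across C4=C5) | C/C1=C/CC/C2=C/[C@@H](O[Si](C(C)C)(C(C)C)O[Si](C(C)C)(C(C)C)OC2)[C@H]([C@H](C)C(=O)OC)[C@@H](OC(=O)C[C@H](C)CO[Si](c3ccccc3)(c3ccccc3)C(C)(C)C)C1
F3 | step 18 | C8 ketone corresponding to 29 | C=C[C@@H](O[Si](CC)(CC)CC)[C@H]([C@H](C)C(=O)OC)C(=O)C/C(C)=C\CCC(=C)CO[Si](C)(C)C(C)(C)C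
F4 | step 21 | O15 diisopropylsilyl (Si–H) ether of 31 | C=C[C@@H](O)[C@H]([C@H](C)C(=O)OC)[C@@H](OC(=O)C[C@H](C)CO[Si](c1ccccc1)(c1ccccc1)C(C)(C)C)C/C(C)=C\CCC(=C)CO[SiH](C(C)C)C(C)C
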